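The 14-membered carbocycle (C1 bears the dienyl side chain, C14 the methoxy group, C15 is the side-chain carbon on C1) is traced back to a linear C2–C14 triene, which is disconnected on both flanks of the Z C7=C8 double bond. That alkene is the feature used: its methyl sits on C8 while C6 and C9 are cis, which is what a syn alkylcopper addition to propyne followed by retentive alkylation delivers. One operation therefore unites the E-homoallylic C9–C14 Grignard reagent (C14 silyl ether), propyne and the Z-homoallylic C2–C6 iodide (C2 PMB ether) through the C8–C9 and C6–C7 bonds. C1 and C15 arrive as a β-keto ester; macro-alkylation and asymmetric hydrogenation set C1 and C14.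

Key step: step 11

Remark: the target SMILES is read as (1R,14S) in this numbering (side chain and OMe trans on the ring; 3Z,7Z,11E), i.e. (1E,5Z,9Z,12R,13S)-13-methoxy-1,5,9-trimethyl-12-(6-methylhepta-1,5-dien-2-yl)cyclotetradeca-1,5,9-triene, and silyl ether 1 is taken as commercially available.

Step 1
Reactants: 1 tert-butyl(but-3-yn-1-yloxy)dimethylsilane
Product: 3 (E)-tert-butyl[(4-iodo-3-methylbut-3-en-1-yl)oxy]dimethylsilane, via (E)-alkenyldimethylalane 2 (not isolated)
Conditions: Me3Al, Cp2ZrCl2 (0.2 equiv), CH2Cl2, 0 °C → rt; then I2, THF, −30 → 0 °C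
Reagents that add atoms: trimethylaluminium, C[Al](C)C; iodine, II
Why: Negishi zirconium-catalysed carboalumination adds methyl and aluminium syn across the terminal alkyne with the metal on the terminal carbon, and iodinolysis of the C–Al bond with retention should give the E iodide that fixes the C11=C12 geometry.

Step 2
Reactants: 3 (E)-tert-butyl[(4-iodo-3-methylbut-3-en-1-yl)oxy]dimethylsilane; 4 oxirane
Product: 6 (E)-6-[(tert-butyldimethylsilyl)oxy]-4-methylhex-3-en-1-ol, via (E)-alkenyllithium 5 (not isolated)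
Conditions: t-BuLi (2.1 equiv), Et2O, −78 °C; then 4, −78 → 0 °C
Reagents that add atoms: none
Why: Iodine–lithium exchange is stereoretentive at the sp2 carbon and the alkenyllithium opens oxirane by SN2 ring opening, which adds C9–C10 without touching the E alkene.

Step 3
Reactants: 6 (E)-6-[(tert-butyldimethylsilyl)oxy]-4-methylhex-3-en-1-ol
Product: 7 (E)-[(6-bromo-3-methylhex-3-en-1-yl)oxy](tert-butyl)dimethylsilane
Conditions: CBr4, PPh3, CH2Cl2, 0 °C
Reagents that add atoms: carbon tetrabromide, BrC(Br)(Br)Br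
Why: Appel bromination, in which the alkoxyphosphonium ion is displaced by bromide in an SN2 reaction under neutral conditions, should leave the silyl ether and the E alkene untouched.

Step 4
Reactants: 7 (E)-[(6-bromo-3-methylhex-3-en-1-yl)oxy](tert-butyl)dimethylsilane
Product: 8 (E)-{6-[(tert-butyldimethylsilyl)oxy]-4-methylhex-3-en-1-yl}magnesium bromide
Conditions: Mg turnings, Et2O, rt → gentle reflux; titrated solution used directly
Reagents that add atoms: magnesium, [Mg]
Why: Grignard formation by insertion of magnesium into the primary C–Br bond is done in diethyl ether because the carbocupration of step 11 needs that solvent, and homoallylic Grignard reagents of trisubstituted alkenes keep their geometry.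

Step 5
Reactants: 1 tert-butyl(but-3-yn-1-yloxy)dimethylsilane; 9 methyl chloroformate
Product: 11 methyl 5-[(tert-butyldimethylsilyl)oxy]pent-2-ynoate, via lithium acetylide 10 (not isolated)
Conditions: n-BuLi, THF, −78 °C; then 9, −78 → 0 °C
Reagents that add atoms: none
Why: Deprotonation of the terminal alkyne and C-acylation of the acetylide by the chloroformate gives the ynoate whose ester carbon becomes C2.

Step 6
Reactants: 11 methyl 5-[(tert-butyldimethylsilyl)oxy]pent-2-ynoate
Product: 13 methyl (Z)-5-[(tert-butyldimethylsilyl)oxy]-3-methylpent-2-enoate, via lithium alkenyl(methyl)cuprate 12 (not isolated)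
Conditions: Me2CuLi (from MeLi and CuI), THF, −78 °C; MeOH, −78 °C, then aq. NH4Cl
Reagents that add atoms: methyllithium, C[Li]
Why: Syn conjugate addition of the Gilman reagent to the ynoate places methyl and copper cis, and protonation with retention at −78 °C (before the adduct can equilibrate through the allenolate) should give the Z enoate in which the C5 chain and C2 are cis.

Step 7
Reactants: 13 methyl (Z)-5-[(tert-butyldimethylsilyl)oxy]-3-methylpent-2-enoate
Product: 14 (Z)-5-[(tert-butyldimethylsilyl)oxy]-3-methylpent-2-en-1-ol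
Conditions: i-Bu2AlH (2.2 equiv), CH2Cl2, −78 °C; aq. potassium sodium tartrate
Reagents that add atoms: none
Why: 1,2-Reduction of the conjugated ester by the aluminium hydride at −78 °C should give the allylic alcohol without touching the Z alkene or the silyl ether.

Step 8
Reactants: 14 (Z)-5-[(tert-butyldimethylsilyl)oxy]-3-methylpent-2-en-1-ol
Product: 15 (Z)-tert-butyl({5-[(4-methoxybenzyl)oxy]-3-methylpent-3-en-1-yl}oxy)dimethylsilane
Conditions: NaH, 4-methoxybenzyl chloride, Bu4NI (cat.), THF/DMF, 0 °C → rt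
Reagents that add atoms: 4-methoxybenzyl chloride, COc1ccc(CCl)cc1
Why: Williamson etherification of the sodium alkoxide masks C2 as a PMB ether that is orthogonal to the silyl ethers.

Step 9
Reactants: 15 (Z)-tert-butyl({5-[(4-methoxybenzyl)oxy]-3-methylpent-3-en-1-yl}oxy)dimethylsilane
Product: 16 (Z)-5-[(4-methoxybenzyl)oxy]-3-methylpent-3-en-1-ol
Conditions: Bu4NF, THF, 0 °C → rt
Reagents that add atoms: none
Why: Fluoride-mediated desilylation frees the C6 hydroxyl while the PMB ether is inert.

Step 10
Reactants: 16 (Z)-5-[(4-methoxybenzyl)oxy]-3-methylpent-3-en-1-ol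
Product: 17 (Z)-1-{[(5-iodo-3-methylpent-2-en-1-yl)oxy]methyl}-4-methoxybenzene
Conditions: I2, PPh3, imidazole, CH2Cl2, 0 °C
Reagents that add atoms: iodine, II
Why: Appel-type iodination converts the primary homoallylic alcohol into the iodide by SN2 displacement, without allylic transposition.

Step 11
Reactants: 8 (E)-{6-[(tert-butyldimethylsilyl)oxy]-4-methylhex-3-en-1-yl}magnesium bromide; 18 propyne; 17 (Z)-1-{[(5-iodo-3-methylpent-2-en-1-yl)oxy]methyl}-4-methoxybenzene
Product: 21 tert-butyl({(3E,7Z,11Z)-13-[(4-methoxybenzyl)oxy]-3,7,11-trimethyltrideca-3,7,11-trien-1-yl}oxy)dimethylsilane, via alkylcopper 19 (not isolated), via (Z)-alkenylcopper 20 (not isolated)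
Conditions: 8 (1.3 equiv), CuBr·SMe2, Et2O/Me2S, −45 °C; 18 (excess), −25 °C, 2 h; then 17, DMPU, P(OEt)3, −25 °C → rt
Reagents that add atoms: none
Why: Transmetalation of 8 with CuBr·SMe2 gives alkylcopper 19 (as its MgBr2 complex), whose C–Cu bond adds across the triple bond of propyne through a four-centre syn transition state, the new C8–C9 bond forming at the internal, methyl-bearing alkyne carbon and copper ending on the terminal carbon C7, cis to C9, in 20. Activated by DMPU and P(OEt)3, 20 is then alkylated by the primary iodide 17 with retention at C7, so C6 takes the place of copper cis to C9 and the C7=C8 alkene is Z. The closest known reaction type is the Normant carbocupration of a terminal alkyne followed by alkylation of the alkenylcopper. No ring is closed and no stereocentre is formed; the two new bonds, C8–C9 and C6–C7, are both skeletal. The step needs branched regioselectivity and configurational integrity of 20, and both are intrinsic to alkylcopper additions to 1-alkynes in diethyl ether as long as 20 is kept below about −20 °C until the iodide is present. Because 8 and 17 carry only ethers and alkenes, nothing else competes for the organocopper.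

Step 12
Reactants: 21 tert-butyl({(3E,7Z,11Z)-13-[(4-methoxybenzyl)oxy]-3,7,11-trimethyltrideca-3,7,11-trien-1-yl}oxy)dimethylsilane
Product: 22 (3E,7Z,11Z)-13-[(4-methoxybenzyl)oxy]-3,7,11-trimethyltrideca-3,7,11-trien-1-ol
Conditions: Bu4NF, THF, 0 °C → rt
Reagents that add atoms: none
Why: Fluoride-mediated desilylation frees the C14 hydroxyl while the PMB ether keeps the two termini differentiated.

Step 13
Reactants: 22 (3E,7Z,11Z)-13-[(4-methoxybenzyl)oxy]-3,7,11-trimethyltrideca-3,7,11-trien-1-ol
Product: 23 (3E,7Z,11Z)-13-[(4-methoxybenzyl)oxy]-3,7,11-trimethyltrideca-3,7,11-trienal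
Conditions: Dess–Martin periodinane, NaHCO3, CH2Cl2, 0 °C; used without storage
Reagents that add atoms: none
Why: Dess–Martin oxidation under bicarbonate buffer gives the β,γ-unsaturated aldehyde without acid or base strong enough to move the C11=C12 alkene into conjugation.

Step 14
Reactants: 23 (3E,7Z,11Z)-13-[(4-methoxybenzyl)oxy]-3,7,11-trimethyltrideca-3,7,11-trienal; 24 ethyl diazoacetate
Product: 25 ethyl (5E,9Z,13Z)-15-[(4-methoxybenzyl)oxy]-5,9,13-trimethyl-3-oxopentadeca-5,9,13-trienoate
Conditions: SnCl2 (10 mol%), CH2Cl2, rt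
Reagents that add atoms: none
Why: In the Roskamp reaction the SnCl2-activated aldehyde is attacked by the diazo carbon and a 1,2-hydride shift with loss of N2 should give the β-keto ester (C14 ketone, C1 methylene, C15 ester) in one nearly neutral step.

Step 15
Reactants: 25 ethyl (5E,9Z,13Z)-15-[(4-methoxybenzyl)oxy]-5,9,13-trimethyl-3-oxopentadeca-5,9,13-trienoate
Product: 26 ethyl (5E,9Z,13Z)-15-hydroxy-5,9,13-trimethyl-3-oxopentadeca-5,9,13-trienoate
Conditions: DDQ (1.2 equiv), CH2Cl2/pH 7 phosphate buffer, 0 °C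
Reagents that add atoms: none
Why: Oxidative PMB cleavage by DDQ (hydride abstraction, then hydrolysis of the oxocarbenium ion) frees the allylic C2 hydroxyl, and cold buffered conditions limit over-oxidation of the allylic alcohol.

Step 16
Reactants: 26 ethyl (5E,9Z,13Z)-15-hydroxy-5,9,13-trimethyl-3-oxopentadeca-5,9,13-trienoate
Product: 27 ethyl (5E,9Z,13Z)-15-bromo-5,9,13-trimethyl-3-oxopentadeca-5,9,13-trienoate
Conditions: CBr4, PPh3, CH2Cl2, −30 → 0 °C
Reagents that add atoms: carbon tetrabromide, BrC(Br)(Br)Br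
Why: Appel bromination at low temperature should give the primary Z allylic bromide by SN2 displacement without allylic transposition, the β-keto ester being inert to the neutral reagent.

Step 17
Reactants: 27 ethyl (5E,9Z,13Z)-15-bromo-5,9,13-trimethyl-3-oxopentadeca-5,9,13-trienoate
Product: 28 ethyl (4E,8Z,12Z)-4,8,12-trimethyl-2-oxocyclotetradeca-4,8,12-triene-1-carboxylate
Conditions: Cs2CO3 (3 equiv), MeCN, 60 °C, 27 added by syringe pump over 12 h (final 2 mM)
Reagents that add atoms: none
Why: Intramolecular SN2 C-alkylation of the soft cesium enolate of the β-keto ester by the primary allylic bromide at high dilution closes the 14-membered ring at C1–C2 (14-exo-tet); no allyl–metal species is involved, so the Z C3=C4 geometry is kept, and C1 is formed as an epimerisable centre that step 18 fixes.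

Step 18
Reactants: 28 ethyl (4E,8Z,12Z)-4,8,12-trimethyl-2-oxocyclotetradeca-4,8,12-triene-1-carboxylate
Product: 29 ethyl (1S,2S,4E,8Z,12Z)-2-hydroxy-4,8,12-trimethylcyclotetradeca-4,8,12-triene-1-carboxylate
Conditions: [RuCl(C6H6)((S)-BINAP)]Cl (1 mol%), H2 (100 atm), CH2Cl2, 50 °C
Reagents that add atoms: none
Why: In this Noyori hydrogenation with dynamic kinetic resolution the C1 epimers of 28 interconvert through the enol faster than either is reduced, hydride transfer within the ruthenium keto ester chelate of the (S)-BINAP catalyst should set C14 as S, and, as with 2-alkoxycarbonylcycloalkanones, the epimer leading to the trans (anti) hydroxy ester should react faster and so set C1 (S here, R in the target once the ester has become the alkene), while isolated trisubstituted alkenes are not reduced by this halide catalyst.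

Step 19
Reactants: 29 ethyl (1S,2S,4E,8Z,12Z)-2-hydroxy-4,8,12-trimethylcyclotetradeca-4,8,12-triene-1-carboxylate
Product: 30 (1S,2S,4E,8Z,12Z)-2-hydroxy-N-methoxy-N,4,8,12-tetramethylcyclotetradeca-4,8,12-triene-1-carboxamide
Conditions: MeNH(OMe)·HCl, AlMe3, CH2Cl2, 0 °C → rt
Reagents that add atoms: N,O-dimethylhydroxylamine hydrochloride, Cl.CNOC
Why: In this Weinreb aminolysis the aluminium amide made from AlMe3 and the amine salt attacks the ester, helped by coordination of the neighbouring hydroxyl, under conditions too weakly basic to epimerise C1.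

Step 20
Reactants: 30 (1S,2S,4E,8Z,12Z)-2-hydroxy-N-methoxy-N,4,8,12-tetramethylcyclotetradeca-4,8,12-triene-1-carboxamide
Product: 31 (1S,2S,4E,8Z,12Z)-N,2-dimethoxy-N,4,8,12-tetramethylcyclotetradeca-4,8,12-triene-1-carboxamide
Conditions: Me3OBF4, 1,8-bis(dimethylamino)naphthalene, CH2Cl2, 0 °C → rt
Reagents that add atoms: trimethyloxonium tetrafluoroborate, C[O+](C)C.F[B-](F)(F)F
Why: O-Methylation with Meerwein's salt and a non-nucleophilic proton sponge avoids alkoxide formation, hence retro-aldol cleavage and β-elimination, and keeps C14 because its C–O bond is not broken.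

Step 21
Reactants: 31 (1S,2S,4E,8Z,12Z)-N,2-dimethoxy-N,4,8,12-tetramethylcyclotetradeca-4,8,12-triene-1-carboxamide; 32 5-bromo-2-methylpent-2-ene
Product: 34 1-[(1S,2S,4E,8Z,12Z)-2-methoxy-4,8,12-trimethylcyclotetradeca-4,8,12-trien-1-yl]-5-methylhex-4-en-1-one, via homoprenylmagnesium bromide 33 (not isolated)
Conditions: 32, Mg, THF, rt; then 31, THF, 0 °C; aq. NH4Cl
Reagents that add atoms: none
Why: In this Weinreb ketone synthesis the Grignard reagent adds once to give a stable magnesium chelate that releases the ketone only on work-up, which puts the homoprenyl chain on C15 without over-addition.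

Step 22
Reactants: 34 1-[(1S,2S,4E,8Z,12Z)-2-methoxy-4,8,12-trimethylcyclotetradeca-4,8,12-trien-1-yl]-5-methylhex-4-en-1-one
Product: 35 (1E,5Z,9Z,12R,13S)-13-methoxy-1,5,9-trimethyl-12-(6-methylhepta-1,5-dien-2-yl)cyclotetradeca-1,5,9-triene
Conditions: Cp2TiMe2 (3 equiv), toluene/THF, 65 °C, dark
Reagents that add atoms: bis(cyclopentadienyl)dimethyltitanium Cp2TiMe2, C[Ti](C)(C1C=CC=C1)C1C=CC=C1
Why: In the Petasis methylenation, thermal loss of methane from Cp2TiMe2 gives the titanium methylidene Cp2Ti=CH2, which undergoes [2+2] cycloaddition with the ketone and cycloreversion to the 1,1-disubstituted alkene, and since the reagent is neither basic nor a strong Lewis acid (it contains no aluminium) it should neither epimerise C1 nor eliminate the β-methoxy group.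

Compound list
1 | tert-butyl(but-3-yn-1-yloxy)dimethylsilane | C#CCCO[Si](C)(C)C(C)(C)C | starting material
2 | (E)-{4-[(tert-butyldimethylsilyl)oxy]-2-methylbut-1-en-1-yl}dimethylalane | C[Al](C)/C=C(\C)CCO[Si](C)(C)C(C)(C)C | intermediate
3 | (E)-tert-butyl[(4-iodo-3-methylbut-3-en-1-yl)oxy]dimethylsilane | I/C=C(\C)CCO[Si](C)(C)C(C)(C)C | intermediate
4 | oxirane | C1CO1 | starting material
5 | (E)-{4-[(tert-butyldimethylsilyl)oxy]-2-methylbut-1-en-1-yl}lithium | [Li]/C=C(\C)CCO[Si](C)(C)C(C)(C)C | intermediate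
6 | (E)-6-[(tert-butyldimethylsilyl)oxy]-4-methylhex-3-en-1-ol | OCC/C=C(\C)CCO[Si](C)(C)C(C)(C)C | intermediate
7 | (E)-[(6-bromo-3-methylhex-3-en-1-yl)oxy](tert-butyl)dimethylsilane | BrCC/C=C(\C)CCO[Si](C)(C)C(C)(C)C | intermediate
8 | (E)-{6-[(tert-butyldimethylsilyl)oxy]-4-methylhex-3-en-1-yl}magnesium bromide | Br[Mg]CC/C=C(\C)CCO[Si](C)(C)C(C)(C)C | intermediate
9 | methyl chloroformate | COC(=O)Cl | starting material
10 | {4-[(tert-butyldimethylsilyl)oxy]but-1-yn-1-yl}lithium | [Li]C#CCCO[Si](C)(C)C(C)(C)C | intermediate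
11 | methyl 5-[(tert-butyldimethylsilyl)oxy]pent-2-ynoate | COC(=O)C#CCCO[Si](C)(C)C(C)(C)C | intermediate
12 | lithium {(E)-4-[(tert-butyldimethylsilyl)oxy]-1-(methoxycarbonyl)-2-methylbut-1-en-1-yl}(methyl)cuprate | [Li+].COC(=O)/C([Cu-]C)=C(/C)CCO[Si](C)(C)C(C)(C)C | intermediate
13 | methyl (Z)-5-[(tert-butyldimethylsilyl)oxy]-3-methylpent-2-enoate | COC(=O)/C=C(/C)CCO[Si](C)(C)C(C)(C)C | intermediate
14 | (Z)-5-[(tert-butyldimethylsilyl)oxy]-3-methylpent-2-en-1-ol | OC/C=C(/C)CCO[Si](C)(C)C(C)(C)C | intermediate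
15 | (Z)-tert-butyl({5-[(4-methoxybenzyl)oxy]-3-methylpent-3-en-1-yl}oxy)dimethylsilane | COc1ccc(COC/C=C(/C)CCO[Si](C)(C)C(C)(C)C)cc1 | intermediate
16 | (Z)-5-[(4-methoxybenzyl)oxy]-3-methylpent-3-en-1-ol | COc1ccc(COC/C=C(/C)CCO)cc1 | intermediate
17 | (Z)-1-{[(5-iodo-3-methylpent-2-en-1-yl)oxy]methyl}-4-methoxybenzene | ICC/C(C)=C\COCc1ccc(OC)cc1 | intermediate
18 | propyne | CC#C | starting material
19 | (E)-{6-[(tert-butyldimethylsilyl)oxy]-4-methylhex-3-en-1-yl}copper (MgBr2 complex) | [Cu]CC/C=C(\C)CCO[Si](C)(C)C(C)(C)C | intermediate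
20 | (1Z,5E)-{8-[(tert-butyldimethylsilyl)oxy]-2,6-dimethylocta-1,5-dien-1-yl}copper | [Cu]/C=C(/C)CC/C=C(\C)CCO[Si](C)(C)C(C)(C)C | intermediate
21 | tert-butyl({(3E,7Z,11Z)-13-[(4-methoxybenzyl)oxy]-3,7,11-trimethyltrideca-3,7,11-trien-1-yl}oxy)dimethylsilane | COc1ccc(COC/C=C(/C)CC/C=C(/C)CC/C=C(\C)CCO[Si](C)(C)C(C)(C)C)cc1 | intermediate
22 | (3E,7Z,11Z)-13-[(4-methoxybenzyl)oxy]-3,7,11-trimethyltrideca-3,7,11-trien-1-ol | COc1ccc(COC/C=C(/C)CC/C=C(/C)CC/C=C(\C)CCO)cc1 | intermediate
23 | (3E,7Z,11Z)-13-[(4-methoxybenzyl)oxy]-3,7,11-trimethyltrideca-3,7,11-trienal | COc1ccc(COC/C=C(/C)CC/C=C(/C)CC/C=C(\C)CC=O)cc1 | intermediate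
24 | ethyl diazoacetate | CCOC(=O)C=[N+]=[N-] | starting material
25 | ethyl (5E,9Z,13Z)-15-[(4-methoxybenzyl)oxy]-5,9,13-trimethyl-3-oxopentadeca-5,9,13-trienoate | COc1ccc(COC/C=C(/C)CC/C=C(/C)CC/C=C(\C)CC(=O)CC(=O)OCC)cc1 | intermediate
26 | ethyl (5E,9Z,13Z)-15-hydroxy-5,9,13-trimethyl-3-oxopentadeca-5,9,13-trienoate | OC/C=C(/C)CC/C=C(/C)CC/C=C(\C)CC(=O)CC(=O)OCC | intermediate
27 | ethyl (5E,9Z,13Z)-15-bromo-5,9,13-trimethyl-3-oxopentadeca-5,9,13-trienoate | BrC/C=C(/C)CC/C=C(/C)CC/C=C(\C)CC(=O)CC(=O)OCC | intermediate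
28 | ethyl (4E,8Z,12Z)-4,8,12-trimethyl-2-oxocyclotetradeca-4,8,12-triene-1-carboxylate | CCOC(=O)C1C/C=C(/C)CC/C=C(/C)CC/C=C(\C)CC1=O | intermediate
29 | ethyl (1S,2S,4E,8Z,12Z)-2-hydroxy-4,8,12-trimethylcyclotetradeca-4,8,12-triene-1-carboxylate | CCOC(=O)[C@H]1C/C=C(/C)CC/C=C(/C)CC/C=C(\C)C[C@@H]1O | intermediate
30 | (1S,2S,4E,8Z,12Z)-2-hydroxy-N-methoxy-N,4,8,12-tetramethylcyclotetradeca-4,8,12-triene-1-carboxamide | CON(C)C(=O)[C@H]1C/C=C(/C)CC/C=C(/C)CC/C=C(\C)C[C@@H]1O | intermediate
31 | (1S,2S,4E,8Z,12Z)-N,2-dimethoxy-N,4,8,12-tetramethylcyclotetradeca-4,8,12-triene-1-carboxamide | CON(C)C(=O)[C@H]1C/C=C(/C)CC/C=C(/C)CC/C=C(\C)C[C@@H]1OC | intermediate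
32 | 5-bromo-2-methylpent-2-ene | CC(C)=CCCBr | starting material
33 | (4-methylpent-3-en-1-yl)magnesium bromide | CC(C)=CCC[Mg]Br | intermediate
34 | 1-[(1S,2S,4E,8Z,12Z)-2-methoxy-4,8,12-trimethylcyclotetradeca-4,8,12-trien-1-yl]-5-methylhex-4-en-1-one | CC(C)=CCCC(=O)[C@H]1C/C=C(/C)CC/C=C(/C)CC/C=C(\C)C[C@@H]1OC | intermediate
35 | (1E,5Z,9Z,12R,13S)-13-methoxy-1,5,9-trimethyl-12-(6-methylhepta-1,5-dien-2-yl)cyclotetradeca-1,5,9-triene | C=C(CCC=C(C)C)[C@H]1C/C=C(/C)CC/C=C(/C)CC/C=C(\C)C[C@@H]1OC | target

Total step count: 22 steps.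
Longest linear sequence: 18 steps (1 → 35 through steps 5–22).

Steps most likely to fail

1. Step 11. The alkylation of the alkenylcopper by an unactivated primary iodide is slow, so thermal decay of the alkenylcopper (dimerisation, loss of geometry) or elimination of the iodide may win. The fallback sets out from alkenylcopper 20 (made from 8 and 18 as in step 11) and iodide 17, and returns at 21. Compound 20 would be quenched with I2 at −40 °C to give the alkenyl iodide tert-butyl{[(3E,7Z)-8-iodo-3,7-dimethylocta-3,7-dien-1-yl]oxy}dimethylsilane F1. Iodide 17 would be converted with Zn dust and LiCl in THF into {(Z)-5-[(4-methoxybenzyl)oxy]-3-methylpent-3-en-1-yl}zinc iodide F2. A Negishi coupling of F1 and F2 with Pd(PPh3)4 in THF at rt would then form C6–C7 with retention of the Z geometry and give 21.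

2. Step 18. The flexible 14-membered ring may not impose the orientation that makes small cyclic keto esters give the trans product, so the two interconverting C1 epimers may be reduced at similar rates and the syn isomer would then contaminate the product; C14 should remain catalyst-controlled. The fallback sets out from open-chain keto ester 25 and returns at 29; it sets C14 first and C1 during ring closure. Compound 25, which has no α-substituent, would be hydrogenated with the same (S)-BINAP ruthenium catalyst to ethyl (3S,5E,9Z,13Z)-3-hydroxy-15-[(4-methoxybenzyl)oxy]-5,9,13-trimethylpentadeca-5,9,13-trienoate F3. DDQ would remove the PMB group to give ethyl (3S,5E,9Z,13Z)-3,15-dihydroxy-5,9,13-trimethylpentadeca-5,9,13-trienoate F4. NBS/Me2S (Corey–Kim conditions, which leave the secondary carbinol alone) would convert only the allylic hydroxyl into ethyl (3S,5E,9Z,13Z)-15-bromo-3-hydroxy-5,9,13-trimethylpentadeca-5,9,13-trienoate F5. Slow addition of F5 to LiN(i-Pr)2 (2.5 equiv) in THF/DMPU at −40 → −10 °C (final 2 mM) would form the chelated dianion. Its intramolecular Fráter–Seebach alkylation, anti to the C13 chain on the lithium chelate, would close the ring at C1–C2 and give the anti hydroxy ester 29. This ring-closing variant is the least precedented part of the fallback.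

3. Step 17. Intermolecular alkylation (oligomers) and O-alkylation of the enolate may compete with closure of the 14-membered ring. The fallback sets out from allylic alcohol 26 and returns at 28. Compound 26 would be converted with methyl chloroformate and pyridine into ethyl (5E,9Z,13Z)-15-[(methoxycarbonyl)oxy]-5,9,13-trimethyl-3-oxopentadeca-5,9,13-trienoate F6. A Tsuji–Trost cyclisation of F6 with Pd(PPh3)4 in THF at 60 °C under high dilution would then give 28; the methoxide released from the carbonate serves as the base, and the keto ester attacks the primary terminus of the allyl–palladium intermediate. Some erosion of the Z C3=C4 geometry through the allyl complex is the price of this route.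

Further compounds
F1 | step 11 | tert-butyl{[(3E,7Z)-8-iodo-3,7-dimethylocta-3,7-dien-1-yl]oxy}dimethylsilane | I/C=C(/C)CC/C=C(\C)CCO[Si](C)(C)C(C)(C)C
F2 | step 11 | {(Z)-5-[(4-methoxybenzyl)oxy]-3-methylpent-3-en-1-yl}zinc iodide | I[Zn]CC/C(C)=C\COCc1ccc(OC)cc1
F3 | step 18 | ethyl (3S,5E,9Z,13Z)-3-hydroxy-15-[(4-methoxybenzyl)oxy]-5,9,13-trimethylpentadeca-5,9,13-trienoate | COc1ccc(COC/C=C(/C)CC/C=C(/C)CC/C=C(\C)C[C@H](O)CC(=O)OCC)cc1
F4 | step 18 | ethyl (3S,5E,9Z,13Z)-3,15-dihydroxy-5,9,13-trimethylpentadeca-5,9,13-trienoate | OC/C=C(/C)CC/C=C(/C)CC/C=C(\C)C[C@H](O)CC(=O)OCC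
F5 | step 18 | ethyl (3S,5E,9Z,13Z)-15-bromo-3-hydroxy-5,9,13-trimethylpentadeca-5,9,13-trienoate | BrC/C=C(/C)CC/C=C(/C)CC/C=C(\C)C[C@H](O)CC(=O)OCC
F6 | step 17 | ethyl (5E,9Z,13Z)-15-[(methoxycarbonyl)oxy]-5,9,13-trimethyl-3-oxopentadeca-5,9,13-trienoate | COC(=O)OC/C=C(/C)CC/C=C(/C)CC/C=C(\C)CC(=O)CC(=O)OCC
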